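## The problem

Target 21 is a flavone. Benzo ring A and pyranone ring C share the C4a–C8a bond; ring C carries the carbonyl at C4, a methoxy group at C3 and, at C2, the 4-hydroxyphenyl ring B. Ring A has no hydrogen left: C5, C6 and C8 bear methoxy groups and C7 a free hydroxyl. Four contiguous oxygens must therefore be placed and one kept different from its neighbours, while the second free phenol at C4′ must be kept apart from the C3 methyl ether. There is no stereocentre, so nothing has to be controlled in space; sp3 centres that appear at C2 and C3 on the way are removed when ring C is aromatised. The pyranone is opened at C2 by hard nucleophiles, and the C5 methoxy group, peri to the carbonyl, is the first ether to fall to Lewis acids. The C7 hydroxyl therefore cannot be unveiled by demethylation and needs a protecting group orthogonal to the one on C4′; tetraoxygenated benzene intermediates also oxidise easily to quinones. The enabling feature is that O1–C8a and C4–C4a sit on neighbouring carbons of ring A, the ortho oxygen/acyl pair that an aryne delivers when it inserts into the acyl–oxygen bond of a carboxylic acid. If C8 is left as hydrogen, the C5 methoxy group next to C4a is the only substituent flanking that aryne and alone decides where oxygen and acyl enter. C8 is then the single open position of ring A, ortho to the C7 hydroxyl, and can be oxygenated last.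

## Retrosynthesis

**21 from 20.** The O–benzyl bond at C4′ is cut last. Benzyl survives fluoride, DDQ, dilute acid, iodination and hot methoxide, and falls to hydrogenolysis, which touches neither the aryl methyl ethers nor the tetrasubstituted C2=C3 bond. It must come after the C8 chemistry, because an aryl iodide would not survive H2 on Pd/C.

**20 from 19 from 18.** The C8–O bond is cut to a C8–I bond and this to C8–H. Carrying the C8 oxygen through the aryne step would flank the aryne on both sides and remove the regiocontrol. In 18, C8 is the only unsubstituted ring A carbon and is ortho to the free C7 hydroxyl, so an electrophile has one place to go. The forward steps must iodinate ring A in preference to ring B (a less activated aryl benzyl ether) and exchange iodide for methoxide without opening the pyranone.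

**18 from 17 from 16.** The C7 hydroxyl is masked as a methoxymethyl ether, removable with dilute protic acid that spares benzyl and the C5 methoxy group. The C2=C3 unsaturation is traced back to the chroman-4-one 16, the oxidation level that the key step gives. Dehydrogenation erases both stereocentres of 16, so its diastereomer mixture is of no consequence.

**16 from 8 and 13 (key disconnection).** O1–C8a, C4–C4a and O1–C2 are cut together. This leaves aryne 14 (released from silyl triflate 8) and α-methoxycinnamic acid 13, with hydroxychalcone 15 as the open-chain intermediate. The neighbouring option, acylating an electron-rich ring A phenol, would have to choose between two ortho positions. Here the positions of oxygen and acyl are fixed by the silyl/triflate pair and the flanking methoxy group. The cut separates a benzene with one ring hydrogen from a one-step acid that already carries C2, C3 with its methoxy group, C4 and ring B. The forward reaction must add the carboxylate oxygen at C8a, shift the acyl group to C4a before the aryl anion is protonated, and close ring C by oxa-Michael addition.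

**13 from 9 and 10.** The C2=C3 bond of the acid is cut by an aldol condensation (through aldol 11 and ester 12). Aldehyde 9 cannot enolise and ester 10 brings the C3 methoxy group in its final form, so no late O-methylation at C3 is needed. The double-bond geometry is irrelevant because it is lost in the key step.

**8 from 5, 4, 3, 2 and 1.** The C–Si and O–Tf bonds are cut by a retro-Brook sequence (through 6 and 7) to bromophenol 5, and the C–Br bond to phenol 4. Phenol 4 is the monoacetal of the symmetric hydroquinone 3, which comes from quinone 2 and this from para-oxidation of commercial phenol 1. The symmetry of 3 makes its two hydroxyls equivalent, so the only price of differentiating them is a statistical monoprotection. In 4 the free hydroxyl, its para position blocked, directs bromine to its own ortho carbon, which becomes the silicon-bearing aryne carbon (future C8a).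

## Roads not taken

**Alternative 1:** Ring A is cut at C4a–C5 and C8–C8a. C5 to C8 come from diisopropyl squarate A1, and C4a/C8a are the C5=C6 bond of a preformed pyranone. Forward, bromopyranone A2 would be metallated at C5 and added to A1 to give the 4-hydroxycyclobutenone A3. Heating opens the four-membered ring to a dienylketene, which closes by 6π electrocyclisation onto the pyranone carbon that becomes C8a and tautomerises to hydroquinone A4.
- Merits: all four ring A oxygens arrive in one step with no regiochemical question, at the flavone oxidation level. Neither a dehydrogenation nor late C8 chemistry is needed.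
- Weak points: the oxygens arrive in the wrong state. A4 has free hydroxyls at C5 and C8 and two like isopropyl ethers at C6 and C7, whereas the target needs methyl at C5, C6 and C8 and hydrogen at C7. After methylation of C5 and C8, removing the isopropyl groups needs a Lewis acid, which attacks the peri C5 methoxy group first. The C6 and C7 hydroxyls would then still have to be told apart. A C5-metallated 4-pyranone also carries its own electrophilic carbonyl and C2/C6 positions, and A2 needs a synthesis of its own.
- Comparison: this road is more direct in building ring A than the chosen one, which spends three steps on C8. The chosen plan sets against this that every oxygen of 16 already carries its final methyl group or a protecting group orthogonal to the others.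

**Alternative 2:** Only C3–C4 is cut. O1 already links C8a to C2 in dialdehyde A6, made by O-alkylation of the fully substituted salicylaldehyde A5. Forward, a triazolium-derived carbene would turn the aromatic aldehyde into an acyl-anion equivalent that adds to the aliphatic aldehyde, closing ring C as the 3-hydroxychroman-4-one A7.
- Merits: ring A is complete before cyclisation, so there is no late C8 oxidation. Both phenols can be benzyl ethers removed in one hydrogenolysis. The sequence after the key step (oxidation to the flavonol, O-methylation, hydrogenolysis) is shorter than the five steps needed here.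
- Weak points: the aromatic aldehyde of A6 has two ortho substituents and an electron-rich ring, so the carbene should prefer the aliphatic aldehyde. The acyl-anion equivalent formed there has an aryloxide in the β position and can expel it, destroying the O1–C2 link, or give the regioisomeric 4-hydroxychroman-3-one. A5 is a hexasubstituted benzene and costs more steps than 8.
- Comparison: this road is better in end-game economy. The chosen plan has to set against it a precursor that is far easier to reach, a tandem process of a known type, and chemoselectivity that does not rest on the hindered aldehyde reacting first.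

**Alternative 3:** C2–C3 and C3–C4 are cut, and C3 is inserted as a one-carbon unit. Forward, benzofuranone A8 would be converted into its silyl enol ether A9, the 2-aryl-3-silyloxybenzofuran. Dibromocarbene from CHBr3 and KOtBu would add across its furan double bond and the cyclopropane would open with loss of bromide to the 3-bromoflavone A10.
- Merits: the flavone oxidation level is reached directly and ring A is complete.
- Weak points: turning the C3 bromide of A10 into the C3 methoxy group is not a simple substitution. Methoxide tends to add at C2 and open or contract the ring, so a metal-mediated C–O coupling at a hindered vinylic bromide would be needed. A8 again requires a fully substituted ring A and is itself prone to oxidation at C2. The free carbene must also spare two electron-rich aryl ethers.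
- Comparison: this road avoids dehydrogenation and late C8 steps. The chosen plan sets against it that the C3 methoxy group arrives with the acid in its final form and that no reactive C3 halide has to be exchanged next to the pyranone.

Key step: step 7

Assumption: the (Z) descriptor of acid 13 means that methoxy and aryl lie on the same side of the double bond (aryl trans to the carboxyl group), the thermodynamically preferred isomer; this geometry is not carried into the target. Chromanone 16 is taken as a racemic cis/trans mixture.

## Steps

Step 1
Reactants: 1 2,3-dimethoxyphenol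
Product: 2 2,3-dimethoxy-1,4-benzoquinone
Conditions: (KSO3)2NO (2.2 equiv), KH2PO4 buffer, H2O/acetone, 0 °C to rt
Reagents that add atoms: potassium nitrosodisulfonate, [O]N(S(=O)(=O)[O-])S(=O)(=O)[O-].[K+].[K+]
Why: Teuber oxidation: one nitroxide equivalent removes the phenolic hydrogen and a second adds at the free para carbon, and loss of imidodisulfonate gives the para-quinone, which is preferred over the ortho-quinone when the para position is open.

Step 2
Reactants: 2 2,3-dimethoxy-1,4-benzoquinone
Product: 3 2,3-dimethoxybenzene-1,4-diol
Conditions: Na2S2O4, EtOAc/H2O, rt, under argon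
Reagents that add atoms: none
Why: Dithionite reduction of a quinone to its hydroquinone; the electron-rich diol should be carried forward at once under inert gas because it reoxidises in air.

Step 3
Reactants: 3 2,3-dimethoxybenzene-1,4-diol
Product: 4 2,3-dimethoxy-4-(methoxymethoxy)phenol
Conditions: NaH (1.0 equiv), MOMCl (0.95 equiv), DMF, 0 °C
Reagents that add atoms: chloromethyl methyl ether, COCCl
Why: Williamson-type O-alkylation of the monosodium salt; the two hydroxyls of 3 are equivalent by symmetry, so the monoether should be the main product of a statistical distribution, separable from diol and bis-ether, both of which can be returned to 3.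

Step 4
Reactants: 4 2,3-dimethoxy-4-(methoxymethoxy)phenol
Product: 5 6-bromo-2,3-dimethoxy-4-(methoxymethoxy)phenol
Conditions: NBS (1.0 equiv), i-Pr2NH (10 mol %), CH2Cl2, −78 to 0 °C
Reagents that add atoms: N-bromosuccinimide, O=C1CCC(=O)N1Br
Why: Amine-mediated ortho-bromination of a phenol (electrophilic aromatic substitution); the free hydroxyl is a stronger ortho director than the acetal ether and its para position is blocked, so bromine should enter C6, and low temperature limits oxidation of the hydroquinone monoether.

Step 5
Reactants: 5 6-bromo-2,3-dimethoxy-4-(methoxymethoxy)phenol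
Product: 8 2,3-dimethoxy-4-(methoxymethoxy)-6-(trimethylsilyl)phenyl trifluoromethanesulfonate, via aryl trimethylsilyl ether 6 (not isolated), via lithium 2-silylphenoxide 7 (not isolated)
Conditions: HMDS, THF, 70 °C, then volatiles removed in vacuo; n-BuLi (1.1 equiv), THF, −78 °C; Tf2O (1.1 equiv), −78 °C to rt
Reagents that add atoms: hexamethyldisilazane, C[Si](C)(C)N[Si](C)(C)C; trifluoromethanesulfonic anhydride, O=S(=O)(OS(=O)(=O)C(F)(F)F)C(F)(F)F
Why: O-silylation, bromine–lithium exchange and 1,3 O-to-C silyl migration (retro-Brook rearrangement) give phenoxide 7, which is triflated in the same flask; exchange is faster than metalation next to the acetal, and the phenoxide should take up Tf2O at −78 °C well before the acetal is activated.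

Step 6
Reactants: 9 4-(benzyloxy)benzaldehyde; 10 methyl methoxyacetate
Product: 13 (Z)-3-[4-(benzyloxy)phenyl]-2-methoxyprop-2-enoic acid, via aldol adduct 11 (not isolated), via methyl ester 12 (not isolated)
Conditions: NaOMe (3 equiv), 10 (3 equiv), MeOH, 0 °C to reflux; then aq. NaOH, reflux; then HCl to pH 2
Reagents that add atoms: sodium hydroxide, [Na+].[OH-]
Why: Aldol condensation of the ester enolate with a non-enolisable aldehyde, E1cB dehydration of 11 to the conjugated ester 12 (aryl trans to the carbonyl group as the thermodynamic isomer) and saponification in the same flask; the acid should be purified by acid–base extraction and crystallisation.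

Step 7
Reactants: 8 2,3-dimethoxy-4-(methoxymethoxy)-6-(trimethylsilyl)phenyl trifluoromethanesulfonate; 13 (Z)-3-[4-(benzyloxy)phenyl]-2-methoxyprop-2-enoic acid
Product: 16 2-[4-(benzyloxy)phenyl]-3,5,6-trimethoxy-7-(methoxymethoxy)chroman-4-one (racemic cis/trans mixture), via aryne 14 (not isolated), via hydroxychalcone 15 (not isolated)
Conditions: 8 (1.5 equiv), 13 (1.0 equiv), CsF (4 equiv), THF, 125 °C, sealed tube
Reagents that add atoms: none
Why: CsF removes the silyl group of 8 with loss of triflate and releases aryne 14 slowly, and the cesium carboxylate of 13 adds through oxygen to the aryne carbon remote from the C5 methoxy group (future C8a), because the aryl anion then develops at C4a where that methoxy group stabilises it inductively. The aryl anion attacks the neighbouring ester carbonyl, which the α-methoxy group activates inductively, through a four-membered transition state, and the acyl group moves from oxygen to C4a (a 1,3 O-to-C acyl shift related to the anionic Fries rearrangement), giving the phenoxide of 15. This phenoxide adds to the enone β-carbon and closes ring C at O1–C2 in a 6-endo-trig oxa-Michael reaction, the same closure as the base-mediated isomerisation of 2′-hydroxychalcones to flavanones. The closest known reaction type is the fluoride-induced insertion of arynes into the C–O bond of carboxylic acids to give ortho-hydroxyaryl ketones, which with cinnamic acids continues to 2-arylchroman-4-ones. The stereocentres at C2 and C3 are under no control beyond the thermodynamic preference for the trans isomer, reached by enolisation at C3 and reversible ring opening; neither is needed, since both are erased in step 8. The step needs regioselective addition to the unsymmetrical aryne and acyl migration faster than protonation of the aryl anion; the first is secured by the single flanking methoxy group with C8 left as hydrogen (the remote C6 and C7 oxygens exert only weak effects), the second by the aprotic medium, excess CsF that holds the acid as its carboxylate, and slow aryne release. The acetal and benzyl ethers are inert to fluoride.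

Step 8
Reactants: 16 2-[4-(benzyloxy)phenyl]-3,5,6-trimethoxy-7-(methoxymethoxy)chroman-4-one
Product: 17 2-[4-(benzyloxy)phenyl]-3,5,6-trimethoxy-7-(methoxymethoxy)-4H-chromen-4-one
Conditions: DDQ (2 equiv), 1,4-dioxane, 100 °C
Reagents that add atoms: none
Why: DDQ dehydrogenation of a flavanone: hydride abstraction from C2, which is benzylic and flanked by O1 and the 4-benzyloxyphenyl donor, gives a stabilised oxocarbenium ion that loses the C3 proton, so both diastereomers converge on the flavone; acetal and benzyl ether should be inert under anhydrous thermal conditions.

Step 9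
Reactants: 17 2-[4-(benzyloxy)phenyl]-3,5,6-trimethoxy-7-(methoxymethoxy)-4H-chromen-4-one
Product: 18 2-[4-(benzyloxy)phenyl]-7-hydroxy-3,5,6-trimethoxy-4H-chromen-4-one
Conditions: 3 M HCl (aq), MeOH/THF, 50 °C
Reagents that add atoms: none
Why: Acid-catalysed acetal exchange removes the methoxymethyl group as dimethoxymethane; aryl methyl ethers, the benzyl ether and the pyranone are stable to dilute protic acid, whereas a Lewis acid would attack the C5 methoxy group.

Step 10
Reactants: 18 2-[4-(benzyloxy)phenyl]-7-hydroxy-3,5,6-trimethoxy-4H-chromen-4-one
Product: 19 2-[4-(benzyloxy)phenyl]-7-hydroxy-8-iodo-3,5,6-trimethoxy-4H-chromen-4-one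
Conditions: NIS (1.05 equiv), DMF, 0 °C to rt
Reagents that add atoms: N-iodosuccinimide, O=C1CCC(=O)N1I
Why: Electrophilic aromatic iodination; C8 is the only unsubstituted carbon of ring A and is ortho to the free C7 hydroxyl and to O1, while ring B is a less activated aryl benzyl ether conjugated with the pyranone, so one equivalent of NIS should iodinate C8 only.

Step 11
Reactants: 19 2-[4-(benzyloxy)phenyl]-7-hydroxy-8-iodo-3,5,6-trimethoxy-4H-chromen-4-one
Product: 20 2-[4-(benzyloxy)phenyl]-7-hydroxy-3,5,6,8-tetramethoxy-4H-chromen-4-one
Conditions: NaOMe (10 equiv), CuI (30 mol %), MeOH/DMF, 110 °C, sealed tube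
Reagents that add atoms: sodium methoxide, [Na+].[O-]C
Why: Ullmann-type copper-mediated methoxylation of an ortho-iodophenoxide, the reaction used to turn ortho-halophenols into guaiacol-type ethers and 8-iodoflavones into 8-methoxyflavones; the C7 phenoxide formed in the medium lowers the electrophilicity of C2 and should protect the pyranone from ring opening by methoxide.

Step 12
Reactants: 20 2-[4-(benzyloxy)phenyl]-7-hydroxy-3,5,6,8-tetramethoxy-4H-chromen-4-one
Product: 21 7-hydroxy-2-(4-hydroxyphenyl)-3,5,6,8-tetramethoxy-4H-chromen-4-one
Conditions: H2 (1 atm), 10% Pd/C, EtOAc/MeOH, rt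
Reagents that add atoms: none
Why: Hydrogenolysis of the benzyl ether; the tetrasubstituted C2=C3 bond of the pyranone, a vinylogous ester, and the aryl methyl ethers should not react at atmospheric pressure.

## Compound list

1 | 2,3-dimethoxyphenol | COc1cccc(O)c1OC | starting material
2 | 2,3-dimethoxy-1,4-benzoquinone | COC1=C(OC)C(=O)C=CC1=O | intermediate
3 | 2,3-dimethoxybenzene-1,4-diol | COc1c(O)ccc(O)c1OC | intermediate
4 | 2,3-dimethoxy-4-(methoxymethoxy)phenol | COCOc1ccc(O)c(OC)c1OC | intermediate
5 | 6-bromo-2,3-dimethoxy-4-(methoxymethoxy)phenol | COCOc1cc(Br)c(O)c(OC)c1OC | intermediate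
6 | [6-bromo-2,3-dimethoxy-4-(methoxymethoxy)phenoxy]trimethylsilane | COCOc1cc(Br)c(O[Si](C)(C)C)c(OC)c1OC | intermediate
7 | lithium 2,3-dimethoxy-4-(methoxymethoxy)-6-(trimethylsilyl)phenoxide | [Li+].[O-]c1c(OC)c(OC)c(OCOC)cc1[Si](C)(C)C | intermediate
8 | 2,3-dimethoxy-4-(methoxymethoxy)-6-(trimethylsilyl)phenyl trifluoromethanesulfonate | COCOc1cc([Si](C)(C)C)c(OS(=O)(=O)C(F)(F)F)c(OC)c1OC | intermediate
9 | 4-(benzyloxy)benzaldehyde | O=Cc1ccc(OCc2ccccc2)cc1 | starting material
10 | methyl methoxyacetate | COCC(=O)OC | starting material
11 | methyl 3-[4-(benzyloxy)phenyl]-3-hydroxy-2-methoxypropanoate (racemic mixture of diastereomers) | COC(C(=O)OC)C(O)c1ccc(OCc2ccccc2)cc1 | intermediate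
12 | methyl (Z)-3-[4-(benzyloxy)phenyl]-2-methoxyprop-2-enoate | CO/C(C(=O)OC)=C\c1ccc(OCc2ccccc2)cc1 | intermediate
13 | (Z)-3-[4-(benzyloxy)phenyl]-2-methoxyprop-2-enoic acid | CO/C(C(=O)O)=C\c1ccc(OCc2ccccc2)cc1 | intermediate
14 | 3,4-dimethoxy-5-(methoxymethoxy)benzyne (1,2-didehydro-3,4-dimethoxy-5-(methoxymethoxy)benzene) | COCOC1=CC#CC(OC)=C1OC | intermediate
15 | (Z)-3-[4-(benzyloxy)phenyl]-1-[2-hydroxy-5,6-dimethoxy-4-(methoxymethoxy)phenyl]-2-methoxyprop-2-en-1-one | CO/C(C(=O)c1c(O)cc(OCOC)c(OC)c1OC)=C\c1ccc(OCc2ccccc2)cc1 | intermediate
16 | 2-[4-(benzyloxy)phenyl]-3,5,6-trimethoxy-7-(methoxymethoxy)chroman-4-one (racemic mixture of C2/C3 diastereomers) | COCOc1cc2OC(c3ccc(OCc4ccccc4)cc3)C(OC)C(=O)c2c(OC)c1OC | intermediate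
17 | 2-[4-(benzyloxy)phenyl]-3,5,6-trimethoxy-7-(methoxymethoxy)-4H-chromen-4-one | COCOc1cc2oc(-c3ccc(OCc4ccccc4)cc3)c(OC)c(=O)c2c(OC)c1OC | intermediate
18 | 2-[4-(benzyloxy)phenyl]-7-hydroxy-3,5,6-trimethoxy-4H-chromen-4-one | COc1c(O)cc2oc(-c3ccc(OCc4ccccc4)cc3)c(OC)c(=O)c2c1OC | intermediate
19 | 2-[4-(benzyloxy)phenyl]-7-hydroxy-8-iodo-3,5,6-trimethoxy-4H-chromen-4-one | COc1c(O)c(I)c2oc(-c3ccc(OCc4ccccc4)cc3)c(OC)c(=O)c2c1OC | intermediate
20 | 2-[4-(benzyloxy)phenyl]-7-hydroxy-3,5,6,8-tetramethoxy-4H-chromen-4-one | COc1c(O)c(OC)c2oc(-c3ccc(OCc4ccccc4)cc3)c(OC)c(=O)c2c1OC | intermediate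
21 | 7-hydroxy-2-(4-hydroxyphenyl)-3,5,6,8-tetramethoxy-4H-chromen-4-one | COc1c(O)c(OC)c2oc(-c3ccc(O)cc3)c(OC)c(=O)c2c1OC | target

## Step count and least certain steps

Total: 12 steps. Longest linear sequence: 11 steps (steps 1 to 5, then 7 to 12); step 6 is the one-step side branch.

**Step 7 (key step).** The aryl anion may be protonated before the acyl group migrates, so that only O-arylation occurs; the bulky trisubstituted acyl group and the ortho methoxy group make the four-membered transition state crowded. The oxa-Michael closure may also stay incomplete, because the α-methoxy group feeds electron density into the β-carbon. The fallback separates insertion from ring closure. It sets out from 8, which is treated with methoxyacetic acid under the same CsF conditions; insertion into a small saturated acid is the best-behaved case of this reaction and should give 1-[2-hydroxy-5,6-dimethoxy-4-(methoxymethoxy)phenyl]-2-methoxyethan-1-one F1. Claisen–Schmidt condensation of F1 with aldehyde 9 (KOH, EtOH, rt) should give hydroxychalcone 15, which is closed with NaOAc in refluxing EtOH. The fallback comes back to the route at 16.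

**Step 3.** Monoprotection of a symmetric diol cannot exceed the statistical distribution, and the diol may oxidise during handling, so material is lost at an early stage. The fallback differentiates the two oxygens through bromine and sets out from quinone 2. Bromine addition and elimination with Et3N in the same flask should give 5-bromo-2,3-dimethoxy-1,4-benzoquinone F2, and Na2S2O4 reduces it to 5-bromo-2,3-dimethoxybenzene-1,4-diol F3. HMDS converts F3 into [(5-bromo-2,3-dimethoxy-1,4-phenylene)bis(oxy)]bis(trimethylsilane) F4. n-BuLi at −78 °C triggers the retro-Brook shift of the silyl group ortho to bromine only; Tf2O and an aqueous work-up that cleaves the remaining silyl ether should give 4-hydroxy-2,3-dimethoxy-6-(trimethylsilyl)phenyl trifluoromethanesulfonate F5. MOMCl and i-Pr2NEt in CH2Cl2 then protect the free phenol. The fallback comes back to the route at 8 and bypasses steps 3 to 5 with the same number of operations.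

**Step 4.** Bromination may lose regioselectivity between the position ortho to the hydroxyl and the one ortho to the acetal ether, or NBS may oxidise the hydroquinone monoether to the quinone. The fallback replaces electrophilic substitution by directed metalation and sets out from 4. Isopropyl isocyanate and Et3N should give 2,3-dimethoxy-4-(methoxymethoxy)phenyl isopropylcarbamate F6. N-silylation in situ (TBSOTf, TMEDA), ortho-lithiation with n-BuLi/TMEDA at −78 °C and a TMSCl quench should give 2,3-dimethoxy-4-(methoxymethoxy)-6-(trimethylsilyl)phenyl isopropylcarbamate F7; the carbamate is a stronger director than the acetal. Cleavage with DBU and Et2NH in MeCN liberates the phenol of 7, which is triflated in the same flask with PhNTf2. The fallback comes back to the route at 8.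

**Step 8.** Hydride abstraction may be slow, and retro-oxa-Michael opening to 15 may compete on prolonged heating; DDQ does not close the open chalcone. The fallback changes the mechanism to enol iodination and dehydroiodination. It sets out from 16 (or a mixture of 16 and 15), which is heated with catalytic I2 in DMSO at 120 °C; this medium also cyclises the open chalcone oxidatively. It comes back to the route at 17; if the acetal is lost to the acid formed, the product is 18 and step 9 is no longer needed. This fallback makes no new compound (F0).

**Step 11.** Reductive loss of iodine back to the C8–H compound and attack of methoxide at C2 with opening of the pyranone are the likely failures, both favoured by the high temperature the copper reaction needs. The fallback removes the free phenoxide and changes the metal; it sets out from 19. Benzylation (BnBr, K2CO3, DMF) should give 7-(benzyloxy)-2-[4-(benzyloxy)phenyl]-8-iodo-3,5,6-trimethoxy-4H-chromen-4-one F8. Palladium-catalysed C–O coupling with methanol (Pd2(dba)3, t-BuBrettPhos, Cs2CO3, toluene/MeOH, 80 °C) should give 7-(benzyloxy)-2-[4-(benzyloxy)phenyl]-3,5,6,8-tetramethoxy-4H-chromen-4-one F9. Hydrogenolysis of both benzyl ethers (H2, Pd/C) brings the fallback back to the route at 21.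

## Further compounds

F1 | step 7 | 1-[2-hydroxy-5,6-dimethoxy-4-(methoxymethoxy)phenyl]-2-methoxyethan-1-one | COCC(=O)c1c(O)cc(OCOC)c(OC)c1OC
F2 | step 3 | 5-bromo-2,3-dimethoxy-1,4-benzoquinone | COC1=C(OC)C(=O)C(Br)=CC1=O
F3 | step 3 | 5-bromo-2,3-dimethoxybenzene-1,4-diol | COc1c(O)cc(Br)c(O)c1OC
F4 | step 3 | [(5-bromo-2,3-dimethoxy-1,4-phenylene)bis(oxy)]bis(trimethylsilane) | COc1c(O[Si](C)(C)C)cc(Br)c(O[Si](C)(C)C)c1OC
F5 | step 3 | 4-hydroxy-2,3-dimethoxy-6-(trimethylsilyl)phenyl trifluoromethanesulfonate | COc1c(O)cc([Si](C)(C)C)c(OS(=O)(=O)C(F)(F)F)c1OC
F6 | step 4 | 2,3-dimethoxy-4-(methoxymethoxy)phenyl isopropylcarbamate | COCOc1ccc(OC(=O)NC(C)C)c(OC)c1OC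
F7 | step 4 | 2,3-dimethoxy-4-(methoxymethoxy)-6-(trimethylsilyl)phenyl isopropylcarbamate | COCOc1cc([Si](C)(C)C)c(OC(=O)NC(C)C)c(OC)c1OC
F0 | step 8 | none | none
F8 | step 11 | 7-(benzyloxy)-2-[4-(benzyloxy)phenyl]-8-iodo-3,5,6-trimethoxy-4H-chromen-4-one | COc1c(OCc2ccccc2)c(I)c2oc(-c3ccc(OCc4ccccc4)cc3)c(OC)c(=O)c2c1OC
F9 | step 11 | 7-(benzyloxy)-2-[4-(benzyloxy)phenyl]-3,5,6,8-tetramethoxy-4H-chromen-4-one | COc1c(OCc2ccccc2)c(OC)c2oc(-c3ccc(OCc4ccccc4)cc3)c(OC)c(=O)c2c1OC
A1 | alternative 1 | diisopropyl squarate (3,4-diisopropoxycyclobut-3-ene-1,2-dione) | CC(C)OC1=C(OC(C)C)C(=O)C1=O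
A2 | alternative 1 | 2-[4-(benzyloxy)phenyl]-5-bromo-3-methoxy-4H-pyran-4-one | COc1c(-c2ccc(OCc3ccccc3)cc2)occ(Br)c1=O
A3 | alternative 1 | 2-[4-(benzyloxy)phenyl]-5-(1-hydroxy-2,3-diisopropoxy-4-oxocyclobut-2-en-1-yl)-3-methoxy-4H-pyran-4-one (racemic) | COc1c(-c2ccc(OCc3ccccc3)cc2)occ(C2(O)C(OC(C)C)=C(OC(C)C)C2=O)c1=O
A4 | alternative 1 | 2-[4-(benzyloxy)phenyl]-5,8-dihydroxy-6,7-diisopropoxy-3-methoxy-4H-chromen-4-one | COc1c(-c2ccc(OCc3ccccc3)cc2)oc2c(O)c(OC(C)C)c(OC(C)C)c(O)c2c1=O
A5 | alternative 2 | 4-(benzyloxy)-2-hydroxy-3,5,6-trimethoxybenzaldehyde | COc1c(OCc2ccccc2)c(OC)c(O)c(C=O)c1OC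
A6 | alternative 2 | 4-(benzyloxy)-2-{1-[4-(benzyloxy)phenyl]-2-oxoethoxy}-3,5,6-trimethoxybenzaldehyde (racemic) | COc1c(OCc2ccccc2)c(OC)c(OC(C=O)c2ccc(OCc3ccccc3)cc2)c(C=O)c1OC
A7 | alternative 2 | 7-(benzyloxy)-2-[4-(benzyloxy)phenyl]-3-hydroxy-5,6,8-trimethoxychroman-4-one (racemic mixture of diastereomers) | COc1c(OCc2ccccc2)c(OC)c2OC(c3ccc(OCc4ccccc4)cc3)C(O)C(=O)c2c1OC
A8 | alternative 3 | 6-(benzyloxy)-2-[4-(benzyloxy)phenyl]-4,5,7-trimethoxy-1-benzofuran-3(2H)-one (racemic) | COc1c(OCc2ccccc2)c(OC)c2OC(c3ccc(OCc4ccccc4)cc3)C(=O)c2c1OC
A9 | alternative 3 | {[6-(benzyloxy)-2-[4-(benzyloxy)phenyl]-4,5,7-trimethoxy-1-benzofuran-3-yl]oxy}(tert-butyl)dimethylsilane | COc1c(OCc2ccccc2)c(OC)c2oc(-c3ccc(OCc4ccccc4)cc3)c(O[Si](C)(C)C(C)(C)C)c2c1OC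
A10 | alternative 3 | 7-(benzyloxy)-2-[4-(benzyloxy)phenyl]-3-bromo-5,6,8-trimethoxy-4H-chromen-4-one | COc1c(OCc2ccccc2)c(OC)c2oc(-c3ccc(OCc4ccccc4)cc3)c(Br)c(=O)c2c1OC
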